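## Retrosynthetic overview

1. Target ⇒ open-chain pentacosa-2,9,11-triyne-1,25-diol. The furan, the only ring, is closed last by forming its C2–O bond. The HOCH2–C≡C–CH2 terminus is the latent furan (O and C5 from CH2OH, C4 and C3 from the alkyne, C2 from the propargylic CH2), unmasked by an aerobic dehydrogenative cycloisomerisation.
2. Triynediol ⇒ sp–sp Cadiot–Chodkiewicz coupling of 15-bromopentadec-14-yn-1-ol (C15 fragment) with deca-2,9-diyn-1-ol (C10 fragment).
3. C15 fragment ⇒ pentadec-14-yn-1-ol ⇒ alkyne zipper of pentadec-2-yn-1-ol ⇒ propargyl alcohol + 1-bromododecane.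
4. C10 fragment ⇒ nona-1,8-diyne + formaldehyde.

Assumption: the target has no stereocentre and no stereogenic double bond, so it is achiral and no stereocontrol is required.

## Route

**Step 1**
Reactants: 1 prop-2-yn-1-ol (propargyl alcohol); 2 1-bromododecane
Product: 4 pentadec-2-yn-1-ol, via dilithiated propargyl alcohol 3 (not isolated)
Conditions: 1 (1.3 equiv), n-BuLi (2.6 equiv), THF/HMPA (5:1), −78 to −20 °C; then 2 (1.0 equiv), −20 °C to rt, 12 h; H2O
Reagents that add atoms: none
Why: Acetylide alkylation of the O,C-dianion, in which the alkynide carbon is far more nucleophilic than the lithium alkoxide, so SN2 displacement of the primary bromide gives the 2-alkyn-1-ol directly.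

**Step 2**
Reactants: 4 pentadec-2-yn-1-ol
Product: 6 pentadec-14-yn-1-ol, via disodium salt of pentadec-14-yn-1-ol 5 (not isolated)
Conditions: NaH (5 equiv), H2N(CH2)3NH2 (solvent), 70 °C, 1 h; then 4, 55 °C, 12 h; H2O, 0 °C
Reagents that add atoms: none
Why: Alkyne zipper reaction, in which the 3-aminopropylamide base walks the triple bond along the chain by reversible propargyl/allenyl deprotonation–reprotonation and irreversible formation of the terminal alkynide 5 pulls the equilibrium to the chain end remote from the alkoxide.

**Step 3**
Reactants: 6 pentadec-14-yn-1-ol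
Product: 7 15-bromopentadec-14-yn-1-ol
Conditions: NBS (1.1 equiv), AgNO3 (10 mol %), acetone, rt, dark, 2 h
Reagents that add atoms: N-bromosuccinimide (NBS), O=C1CCC(=O)N1Br
Why: AgNO3-catalysed electrophilic bromination of the terminal alkyne C–H by NBS is selective for the sp C–H and leaves the primary alcohol untouched.

**Step 4**
Reactants: 8 nona-1,8-diyne
Product: 10 deca-2,9-diyn-1-ol, via lithium nona-1,8-diyn-1-ide 9 (not isolated)
Conditions: 8 (3 equiv), n-BuLi (1.0 equiv), THF, −78 °C; (CH2O)n (1.5 equiv), −78 °C to rt; H2O; excess 8 recovered by distillation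
Reagents that add atoms: paraformaldehyde (reacting as formaldehyde), C=O
Why: Alkyne hydroxymethylation by 1,2-addition of the lithium alkynide to formaldehyde, with the threefold excess of diyne over n-BuLi keeping double addition statistically low (about 10:1 mono to bis).

**Step 5**
Reactants: 7 15-bromopentadec-14-yn-1-ol; 10 deca-2,9-diyn-1-ol
Product: 11 pentacosa-2,9,11-triyne-1,25-diol
Conditions: 10 (1.3 equiv), CuCl (10 mol %), NH2OH·HCl (30 mol %), 30% aq. n-BuNH2/MeOH, 0 °C; then 7 (1.0 equiv) in Et2O added dropwise, 0 °C to rt
Reagents that add atoms: none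
Why: Cadiot–Chodkiewicz coupling, a CuCl/amine-catalysed sp–sp cross-coupling of terminal alkyne 10 with 1-bromoalkyne 7, in which NH2OH·HCl holds copper in the monovalent state to suppress oxidative homocoupling and both free hydroxyls are tolerated.

**Step 6**
Reactants: 11 pentacosa-2,9,11-triyne-1,25-diol
Product: 14 21-(furan-2-yl)henicosa-14,16-diyn-1-ol, via 2-ynal 12 (not isolated), via 2,3-dienal 13 (not isolated)
Conditions: CuI (10 mol %), 2,2'-bipyridine (10 mol %), TEMPO (10 mol %), Et3N (3 equiv), DMA (0.05 M), O2 (1 atm), 25 °C, until the propargylic CH2OH is consumed (about 3 h); then argon sparge, ascorbic acid (20 mol %), 100 °C, 6 h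
Reagents that add atoms: none
Why: Proposed new method: an aerobic dehydrogenative cycloisomerisation of a primary 2-alkyn-1-ol to a 2-alkylfuran under one CuI catalyst, reasoned as follows: (a) the CuI/bipyridine/TEMPO ((2,2,6,6-tetramethylpiperidin-1-yl)oxyl)/O2 couple oxidises the propargylic CH2OH of 11 to 2-ynal 12, and because this is the more acidic alcohol with the weaker α-C–H it should react at least tenfold faster than the saturated CH2OH at C25, while no terminal alkyne remains that could dimerise oxidatively; (b) Et3N shifts the γ-proton of 12, acidified by conjugation to the formyl group, to give 2,3-dienal 13 (racemic, transient); (c) monovalent copper, restored by ascorbic acid once O2 is removed, π-activates the distal allene double bond and the formyl oxygen closes the ring by 5-endo attack on C4, which is the new C–O bond, after which proton transfer gives the aromatic furan as an irreversible sink that leaves the internal 1,3-diyne and the remote alcohol unchanged; the closest known reaction types are the CuI/TEMPO-type aerobic oxidation of primary alcohols to aldehydes and the CuI/Et3N cycloisomerisation of alkynyl ketones to furans through allenyl ketones, which have not been merged into one relay starting from an alkynol.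

## Compound list

1 | prop-2-yn-1-ol (propargyl alcohol) | C#CCO | starting material
2 | 1-bromododecane | CCCCCCCCCCCCBr | starting material
3 | dilithiated propargyl alcohol (lithium 3-lithioprop-2-yn-1-olate, formed in situ) | [Li+].[Li+].[O-]CC#[C-] | intermediate
4 | pentadec-2-yn-1-ol | CCCCCCCCCCCCC#CCO | intermediate
5 | disodium salt of pentadec-14-yn-1-ol (alkoxide and terminal alkynide, formed in situ) | [Na+].[Na+].[O-]CCCCCCCCCCCCCC#[C-] | intermediate
6 | pentadec-14-yn-1-ol | OCCCCCCCCCCCCCC#C | intermediate
7 | 15-bromopentadec-14-yn-1-ol | OCCCCCCCCCCCCCC#CBr | intermediate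
8 | nona-1,8-diyne | C#CCCCCCC#C | starting material
9 | lithium nona-1,8-diyn-1-ide (formed in situ) | [Li+].[C-]#CCCCCCC#C | intermediate
10 | deca-2,9-diyn-1-ol | OCC#CCCCCCC#C | intermediate
11 | pentacosa-2,9,11-triyne-1,25-diol | OCC#CCCCCCC#CC#CCCCCCCCCCCCCCO | intermediate
12 | 25-hydroxypentacosa-2,9,11-triynal (2-ynal, formed in situ) | O=CC#CCCCCCC#CC#CCCCCCCCCCCCCCO | intermediate
13 | 25-hydroxypentacosa-2,3-diene-9,11-diynal (2,3-dienal, racemic allene, formed in situ) | O=CC=C=CCCCCC#CC#CCCCCCCCCCCCCCO | intermediate
14 | 21-(furan-2-yl)henicosa-14,16-diyn-1-ol (achiral) | OCCCCCCCCCCCCCC#CC#CCCCCc1ccco1 | target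

## Step count and risks

Total steps: 6. Longest linear sequence: 5 (steps 1, 2, 3, 5, 6); step 4 is a one-step side branch.

**Most likely to fail, 1: step 6 (the proposed new step).** Possible failures are competing oxidation of the C25 alcohol, amine-induced oligomerisation of 2-ynal 12, and sluggish isomerisation to 13. The fallback uses known chemistry and still closes the furan through a C–O bond. It sets out from 7 and comes back to the route at 14. Cadiot–Chodkiewicz coupling of 7 with hepta-1,6-diyne (5 equiv; CuCl, NH2OH·HCl, n-BuNH2, MeOH, 0 °C) gives docosa-14,16,21-triyn-1-ol F1. Commercially available ethyl (Z)-3-iodoacrylate is reduced with i-Bu2AlH (CH2Cl2, −78 °C) to (Z)-3-iodoprop-2-en-1-ol F2. Sonogashira coupling of F1 with F2 (Pd(PPh3)2Cl2, CuI, Et3N, THF, rt) gives (2Z)-pentacos-2-ene-4,9,11-triyne-1,25-diol F3. AgNO3 on silica gel (10 mol %, CH2Cl2, rt) then effects the known cycloisomerisation of the (Z)-2-en-4-yn-1-ol, by 5-exo-dig attack of the allylic hydroxyl on C4 followed by aromatisation, to give 14.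

**Most likely to fail, 2: step 5.** The risk is reductive homocoupling of 7 and difficult separation of three polar diols. The fallback reverses the order of the two C–C bond formations. It sets out from 7 and 8, makes step 4 unnecessary, and comes back at 11. Cadiot–Chodkiewicz coupling of 7 with a fivefold excess of the volatile hydrocarbon 8 (CuCl, NH2OH·HCl, n-BuNH2, MeOH/Et2O, 0 °C) gives tetracosa-14,16,23-triyn-1-ol F4, a mono-alcohol that is easily separated from hydrocarbon by-products. Double deprotonation with EtMgBr (2.2 equiv, THF, 45 °C) and addition of (CH2O)n then hydroxymethylates the terminal alkyne to give 11.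

**Most likely to fail, 3: step 4.** The risk is the statistical mono-functionalisation of a symmetrical diyne, with bis-adduct formation and loss of volatile 8. The fallback is a linear build with no statistical step. It sets out from 1 and comes back at 10. Dianion 3 (n-BuLi, 2 equiv, THF/HMPA) is alkylated chemoselectively at the C–Br end of 1-bromo-5-chloropentane to give 8-chlorooct-2-yn-1-ol F5. Displacement of chloride with LiC≡CH·H2NCH2CH2NH2 (3 equiv, NaI 10 mol %, DMSO, rt) gives 10.

## Further compounds

F1 | step 6 | docosa-14,16,21-triyn-1-ol | C#CCCCC#CC#CCCCCCCCCCCCCCO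
F2 | step 6 | (Z)-3-iodoprop-2-en-1-ol | OC/C=C\I
F3 | step 6 | (2Z)-pentacos-2-ene-4,9,11-triyne-1,25-diol | OC/C=C\C#CCCCC#CC#CCCCCCCCCCCCCCO
F4 | step 5 | tetracosa-14,16,23-triyn-1-ol | C#CCCCCCC#CC#CCCCCCCCCCCCCCO
F5 | step 4 | 8-chlorooct-2-yn-1-ol | OCC#CCCCCCCl
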